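**Retrosynthetic overview**
- The depside ester C(=O)–O bond is cut late: ring A aroyl chloride 16 plus ring B phenol 11. One acidolysis of the MOM ethers and the tert-butyl ester then ends the route.
- Ring B is the only ring that is built. It is hexasubstituted: C1 CO2H, C2 OH, C3 CHO, C4 OH, C5 O-acyl, C6 CH3, i.e. oxygen on C2, C4 and C5 next to the adjacent C6-methyl and C1-carboxyl carbons. Bonds C1–C2 and C5–C6 come from a [4+2] cycloaddition of the 1,1,3,4-tetraoxygenated diene 4 with ynoate 5, aromatised by loss of methanol. The C5 oxygen enters as a benzyl ether and is therefore distinguished from the two phenols.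
- The single unsubstituted carbon of ring B (C3) is formylated after the annulation. Ring A is bought as an arene (12) and formylated ortho to its phenol.
- Order of ring formation: ring B in step 3; ring A purchased; union in step 11.

Key step: step 3

Remarks: Compounds 1, 5 and 12 are taken as purchasable. Ring B is numbered as the benzoic acid (C1 = carboxyl-bearing carbon); ring A likewise. Compound 3 is expected as an E/Z mixture whose geometry is erased in step 2. Diene 4 is drawn as the 1Z,3Z isomer expected from kinetic enolisation; a 3E isomer would converge on the same arene. The target has no stereocentre.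

**Step 1**
Reactants: 1 methyl 4-(benzyloxy)-3-oxobutanoate; 2 chlorotrimethylsilane
Product: 3 methyl 4-(benzyloxy)-3-(trimethylsilyloxy)but-2-enoate
Conditions: Et3N, hexane, rt
Reagents that add atoms: none
Why: Soft enolisation and O-silylation of the conjugated enol of the β-keto ester (silyl enol ether formation) should give the β-silyloxy enoate, the benzyl ether being inert.

**Step 2**
Reactants: 3 methyl 4-(benzyloxy)-3-(trimethylsilyloxy)but-2-enoate; 2 chlorotrimethylsilane
Product: 4 (1Z,3Z)-4-(benzyloxy)-1-methoxy-1,3-bis(trimethylsilyloxy)buta-1,3-diene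
Conditions: LiN(i-Pr)2, THF, −78 °C; then 2, −78 °C → rt; used crude
Reagents that add atoms: none
Why: γ-Deprotonation of the vinylogous ester gives the extended dienolate, which is O-silylated on the ester oxygen (silyl ketene acetal formation, the standard preparation of 1-methoxy-1,3-bis(silyloxy)butadienes); the benzyloxy group is expected anti to C2, on the outer side of the s-cis diene.

**Step 3**
Reactants: 4 (1Z,3Z)-4-(benzyloxy)-1-methoxy-1,3-bis(trimethylsilyloxy)buta-1,3-diene; 5 tert-butyl but-2-ynoate
Product: 8 tert-butyl 5-(benzyloxy)-2,4-dihydroxy-6-methylbenzoate, via cyclohexa-1,4-diene cycloadduct 6 (not isolated), via aryl bis(trimethylsilyl) ether 7 (not isolated)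
Conditions: 4 (2 equiv), toluene, sealed tube, 120 °C; then 1 M aq. HCl, THF, 0 °C
Reagents that add atoms: none
Why: The electron-rich diene 4 and the electron-poor ynoate 5 should combine in a normal-demand, strongly asynchronous [4+2] cycloaddition, the bond from the benzyloxy-bearing C4 of 4 to the methyl-bearing β-carbon of 5 leading and the bond from the ketene acetal carbon C1 to the ester-bearing α-carbon following; the closest known reaction type is the Diels–Alder benzannulation of 1,1,3-trioxygenated silyloxy dienes with β-alkyl acetylenic esters. Ring B is closed in this intermolecular [4+2] mode as the cyclohexa-1,4-diene 6, whose only sp3 carbons are the mixed ketal carbon and the CH(OBn) carbon. Loss of methoxide from the bis-allylic ketal (or collapse of the desilylated hemiketal) and of the proton on the CH(OBn) carbon gives arene 7, and the aryl silyl ethers are cleaved in the acidic work-up; no stereocentre survives, so the two transient centres of 6 need no control. Regioselectivity is required and rests on the largest HOMO coefficient at C4 of 4 (pushed by the 3-silyloxy group and, through the diene, by the ketene acetal) meeting the largest LUMO coefficient at the β-carbon of 5. Aromatisation by loss of methanol alone is also required: the benzyloxy carbon carries a hydrogen but no second leaving group, and the ketal Si–O bond is cleaved at silicon, so the benzyl ether and both ring oxygens are retained.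

**Step 4**
Reactants: 8 tert-butyl 5-(benzyloxy)-2,4-dihydroxy-6-methylbenzoate
Product: 9 tert-butyl 5-(benzyloxy)-3-formyl-2,4-dihydroxy-6-methylbenzoate
Conditions: MgCl2, Et3N, (CH2O)n, MeCN, reflux; then 1 M aq. HCl, 0 °C
Reagents that add atoms: paraformaldehyde (as formaldehyde), C=O
Why: Casnati–Skattebøl ortho-formylation, in which the magnesium phenoxide delivers formaldehyde to the ortho carbon and a second formaldehyde oxidises the hydroxymethyl stage by hydride transfer; C3 is the only free ring carbon and the basic medium spares the tert-butyl ester and benzyl ether.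

**Step 5**
Reactants: 9 tert-butyl 5-(benzyloxy)-3-formyl-2,4-dihydroxy-6-methylbenzoate
Product: 10 tert-butyl 5-(benzyloxy)-3-formyl-2,4-bis(methoxymethoxy)-6-methylbenzoate
Conditions: NaH (2.5 equiv), MOMCl (3 equiv), DMF, 0 °C → rt
Reagents that add atoms: chloromethyl methyl ether, COCCl
Why: Williamson-type O-alkylation of both sodium phenoxides with the highly reactive chloromethyl ether should mask the two chelated phenols as acetals that survive hydrogenolysis and acylation and leave in acid.

**Step 6**
Reactants: 10 tert-butyl 5-(benzyloxy)-3-formyl-2,4-bis(methoxymethoxy)-6-methylbenzoate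
Product: 11 tert-butyl 3-formyl-5-hydroxy-2,4-bis(methoxymethoxy)-6-methylbenzoate
Conditions: H2 (1 atm), Pd/C (10% palladium on carbon), EtOAc, rt, stopped at full conversion
Reagents that add atoms: none
Why: Catalytic hydrogenolysis of the aryl benzyl ether should be much faster than reduction of the hindered, di-ortho-alkoxylated aldehyde at 1 atm, while MOM ethers and the tert-butyl ester are inert, so only the C5 phenol is unveiled.

**Step 7**
Reactants: 12 methyl 2-hydroxy-4-methoxy-6-methylbenzoate
Product: 13 methyl 3-formyl-2-hydroxy-4-methoxy-6-methylbenzoate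
Conditions: MgCl2, Et3N, (CH2O)n, MeCN, reflux; then 1 M aq. HCl, 0 °C
Reagents that add atoms: paraformaldehyde (as formaldehyde), C=O
Why: Casnati–Skattebøl ortho-formylation is specific for the position ortho to the phenol, and C3 is the only such position that is free (C5 is para to the hydroxyl and is not addressed by the magnesium chelate).

**Step 8**
Reactants: 13 methyl 3-formyl-2-hydroxy-4-methoxy-6-methylbenzoate
Product: 14 methyl 3-formyl-4-methoxy-2-(methoxymethoxy)-6-methylbenzoate
Conditions: NaH, MOMCl, DMF, 0 °C → rt
Reagents that add atoms: chloromethyl methyl ether, COCCl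
Why: O-Alkylation of the sodium phenoxide (Williamson-type acetal formation) should mask the chelated phenol so that the derived acid chloride carries no free hydroxyl.

**Step 9**
Reactants: 14 methyl 3-formyl-4-methoxy-2-(methoxymethoxy)-6-methylbenzoate
Product: 15 3-formyl-4-methoxy-2-(methoxymethoxy)-6-methylbenzoic acid
Conditions: LiOH·H2O (excess), THF/MeOH/H2O, 60 °C; then 1 M HCl to pH 4, 0 °C
Reagents that add atoms: lithium hydroxide, [Li+].[OH-]
Why: Saponification of the methyl ester; the acetal is base-stable, the non-enolisable aldehyde flanked by two alkoxy groups should tolerate warm dilute hydroxide, and cold acidification to pH 4 keeps the MOM ether.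

**Step 10**
Reactants: 15 3-formyl-4-methoxy-2-(methoxymethoxy)-6-methylbenzoic acid
Product: 16 3-formyl-4-methoxy-2-(methoxymethoxy)-6-methylbenzoyl chloride
Conditions: 1-chloro-N,N,2-trimethylprop-1-en-1-amine, CH2Cl2, 0 °C → rt; concentrated and used at once
Reagents that add atoms: 1-chloro-N,N,2-trimethylprop-1-en-1-amine, CC(C)=C(Cl)N(C)C
Why: The α-chloroenamine converts the acid into the acid chloride under neutral conditions without HCl, which the ortho MOM ether would not tolerate (acid chloride formation).

**Step 11**
Reactants: 11 tert-butyl 3-formyl-5-hydroxy-2,4-bis(methoxymethoxy)-6-methylbenzoate; 16 3-formyl-4-methoxy-2-(methoxymethoxy)-6-methylbenzoyl chloride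
Product: 17 tert-butyl 3-formyl-5-{[3-formyl-4-methoxy-2-(methoxymethoxy)-6-methylbenzoyl]oxy}-2,4-bis(methoxymethoxy)-6-methylbenzoate
Conditions: Et3N, DMAP (4-(dimethylamino)pyridine), CH2Cl2, 0 °C → rt
Reagents that add atoms: none
Why: DMAP-assisted nucleophilic acyl substitution of the aroyl chloride by the only free hydroxyl of 11 should give the depside ester, no other nucleophilic site being present in either partner.

**Step 12**
Reactants: 17 tert-butyl 3-formyl-5-{[3-formyl-4-methoxy-2-(methoxymethoxy)-6-methylbenzoyl]oxy}-2,4-bis(methoxymethoxy)-6-methylbenzoate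
Product: 18 target
Conditions: TFA/CH2Cl2/H2O, 0 °C → rt
Reagents that add atoms: none
Why: Acidolysis should cleave the three MOM acetals via oxocarbenium ions and the tert-butyl ester by loss of the tert-butyl cation, while the di-ortho-substituted depside ester is shielded from solvolysis and the freed phenols chelate the neighbouring carbonyls.

**Compound list**
1 | methyl 4-(benzyloxy)-3-oxobutanoate | COC(=O)CC(=O)COCc1ccccc1 | starting material
2 | chlorotrimethylsilane | C[Si](C)(C)Cl | starting material
3 | methyl 4-(benzyloxy)-3-(trimethylsilyloxy)but-2-enoate (E/Z mixture) | COC(=O)C=C(COCc1ccccc1)O[Si](C)(C)C | intermediate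
4 | (1Z,3Z)-4-(benzyloxy)-1-methoxy-1,3-bis(trimethylsilyloxy)buta-1,3-diene | CO/C(O[Si](C)(C)C)=C/C(O[Si](C)(C)C)=C/OCc1ccccc1 | intermediate
5 | tert-butyl but-2-ynoate | CC#CC(=O)OC(C)(C)C | starting material
6 | tert-butyl 3-(benzyloxy)-6-methoxy-2-methyl-4,6-bis(trimethylsilyloxy)cyclohexa-1,4-diene-1-carboxylate (racemic diastereomer mixture, formed in the flask) | COC1(O[Si](C)(C)C)C=C(O[Si](C)(C)C)C(OCc2ccccc2)C(C)=C1C(=O)OC(C)(C)C | intermediate
7 | tert-butyl 3-(benzyloxy)-2-methyl-4,6-bis(trimethylsilyloxy)benzoate (formed in the flask) | Cc1c(OCc2ccccc2)c(O[Si](C)(C)C)cc(O[Si](C)(C)C)c1C(=O)OC(C)(C)C | intermediate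
8 | tert-butyl 5-(benzyloxy)-2,4-dihydroxy-6-methylbenzoate | Cc1c(OCc2ccccc2)c(O)cc(O)c1C(=O)OC(C)(C)C | intermediate
9 | tert-butyl 5-(benzyloxy)-3-formyl-2,4-dihydroxy-6-methylbenzoate | Cc1c(OCc2ccccc2)c(O)c(C=O)c(O)c1C(=O)OC(C)(C)C | intermediate
10 | tert-butyl 5-(benzyloxy)-3-formyl-2,4-bis(methoxymethoxy)-6-methylbenzoate | Cc1c(OCc2ccccc2)c(OCOC)c(C=O)c(OCOC)c1C(=O)OC(C)(C)C | intermediate
11 | tert-butyl 3-formyl-5-hydroxy-2,4-bis(methoxymethoxy)-6-methylbenzoate | Cc1c(O)c(OCOC)c(C=O)c(OCOC)c1C(=O)OC(C)(C)C | intermediate
12 | methyl 2-hydroxy-4-methoxy-6-methylbenzoate | COC(=O)c1c(C)cc(OC)cc1O | starting material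
13 | methyl 3-formyl-2-hydroxy-4-methoxy-6-methylbenzoate | COC(=O)c1c(C)cc(OC)c(C=O)c1O | intermediate
14 | methyl 3-formyl-4-methoxy-2-(methoxymethoxy)-6-methylbenzoate | COCOc1c(C=O)c(OC)cc(C)c1C(=O)OC | intermediate
15 | 3-formyl-4-methoxy-2-(methoxymethoxy)-6-methylbenzoic acid | COCOc1c(C=O)c(OC)cc(C)c1C(=O)O | intermediate
16 | 3-formyl-4-methoxy-2-(methoxymethoxy)-6-methylbenzoyl chloride | COCOc1c(C=O)c(OC)cc(C)c1C(=O)Cl | intermediate
17 | tert-butyl 3-formyl-5-{[3-formyl-4-methoxy-2-(methoxymethoxy)-6-methylbenzoyl]oxy}-2,4-bis(methoxymethoxy)-6-methylbenzoate | COCOc1c(C=O)c(OC)cc(C)c1C(=O)Oc1c(C)c(C(=O)OC(C)(C)C)c(OCOC)c(C=O)c1OCOC | intermediate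
18 | 3-formyl-5-[(3-formyl-2-hydroxy-4-methoxy-6-methylbenzoyl)oxy]-2,4-dihydroxy-6-methylbenzoic acid | COc1cc(C)c(C(=O)Oc2c(C)c(C(=O)O)c(O)c(C=O)c2O)c(O)c1C=O | target

**Step count**
Total: 12 steps. Longest linear sequence: 8 steps (1, 2, 3, 4, 5, 6, 11, 12).

**Steps most likely to fail**

1. Step 3. The cycloaddition of the β-methyl ynoate may be slower than thermal degradation of the diene (silyl shifts, adventitious hydrolysis). The aromatisation may also partly proceed by loss of silanol instead of methanol, leaving a methyl ether. The fallback sets out from 4 and replaces the alkyne by an allene, whose α,β-double bond is a markedly better 2π partner. tert-Butyl buta-2,3-dienoate F1 would be made from tert-butyl (triphenylphosphoranylidene)acetate, acetyl chloride and Et3N in CH2Cl2 (Wittig reaction with ketene formed in the flask). Diene 4 and F1 in toluene at 60–80 °C should give tert-butyl 3-(benzyloxy)-6-methoxy-2-methylidene-4,6-bis(trimethylsilyloxy)cyclohex-4-ene-1-carboxylate F2, with C4 of the diene bonded to the central allene carbon. β-Elimination of methanol next to the ester and a 1,3-hydrogen shift of the exocyclic methylene would lead to 7. The same acidic work-up returns to the route at 8.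

2. Step 11. Acyl transfer between two di-ortho-substituted partners may be slow, and meanwhile the acid chloride can attack its own MOM group or hydrolyse. The fallback sets out from 13 and 11 and drops the protecting group next to the acyl carbon. Hydrolysis of 13 (KOH, aq. DMSO, 80 °C; then cold HCl) should give 3-formyl-2-hydroxy-4-methoxy-6-methylbenzoic acid F3, whose doubly chelated hydroxyl is not acylated. Carbodiimide coupling of F3 with 11 (N,N'-dicyclohexylcarbodiimide, catalytic DMAP, CH2Cl2, rt) should give tert-butyl 3-formyl-5-[(3-formyl-2-hydroxy-4-methoxy-6-methylbenzoyl)oxy]-2,4-bis(methoxymethoxy)-6-methylbenzoate F4. TFA/CH2Cl2/H2O then returns to the route at 18.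

3. Step 12. Formaldehyde and methoxymethyl cations set free from three acetals may be captured by the newly freed salicylic acid unit (cyclic methylene acetal) or by ring A. The long acid exposure may also cause acyl migration or cleavage of the depside. The fallback sets out from 17 and separates the two acidolyses. Catalytic HCl in i-PrOH/THF at 40 °C should remove the MOM groups as the mixed formal while the carboxyl is still blocked, giving tert-butyl 3-formyl-5-[(3-formyl-2-hydroxy-4-methoxy-6-methylbenzoyl)oxy]-2,4-dihydroxy-6-methylbenzoate F5. A short treatment with TFA/CH2Cl2 at 0 °C, now free of any formaldehyde source, returns to the route at 18.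

**Further compounds**
F1 | step 3 | tert-butyl buta-2,3-dienoate | C=C=CC(=O)OC(C)(C)C
F2 | step 3 | tert-butyl 3-(benzyloxy)-6-methoxy-2-methylidene-4,6-bis(trimethylsilyloxy)cyclohex-4-ene-1-carboxylate (racemic diastereomer mixture) | COC1(O[Si](C)(C)C)C=C(O[Si](C)(C)C)C(OCc2ccccc2)C(=C)C1C(=O)OC(C)(C)C
F3 | step 11 | 3-formyl-2-hydroxy-4-methoxy-6-methylbenzoic acid | COc1cc(C)c(C(=O)O)c(O)c1C=O
F4 | step 11 | tert-butyl 3-formyl-5-[(3-formyl-2-hydroxy-4-methoxy-6-methylbenzoyl)oxy]-2,4-bis(methoxymethoxy)-6-methylbenzoate | COc1cc(C)c(C(=O)Oc2c(C)c(C(=O)OC(C)(C)C)c(OCOC)c(C=O)c2OCOC)c(O)c1C=O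
F5 | step 12 | tert-butyl 3-formyl-5-[(3-formyl-2-hydroxy-4-methoxy-6-methylbenzoyl)oxy]-2,4-dihydroxy-6-methylbenzoate | COc1cc(C)c(C(=O)Oc2c(C)c(C(=O)OC(C)(C)C)c(O)c(C=O)c2O)c(O)c1C=O
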